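## Retrosynthetic overview
1. The γ-lactone is opened to a 2-(hydroxymethyl)benzoate, which comes from reduction of the 2-formylbenzoate 8.
2. The lactone CH2 carbon comes from formaldehyde, added by ortho-specific Mg-phenoxide formylation of phenol 7. C2 is the only open ortho site of 7, so the regiochemistry is fixed.
3. The aryl–O–CH2 bond comes from a Mitsunobu reaction between the more acidic 4-OH of methyl 3-O-methylgallate (6) and allylic alcohol 5. The chain also serves as the O-4 protecting group.
4. Chain 5 comes from (E,E)-farnesyl acetate (1) by terminal bromohydrin formation and radical debromination (net Markovnikov hydration), peracetylation, then selective removal of the primary acetate.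
5. Ring order: the benzene ring is purchased. The γ-lactone is the only ring formed, and it closes in the last step.

Assumption 1: the target has no stereocentre, so "single enantiomer" reduces to the 2E,6E geometry. This geometry is bought in with 1 and is never touched.
Assumption 2: compounds 1 and 6 are taken as commercial. Reagents are given by name and SMILES within the steps and are not numbered.

## Route

**Step 1**
Reactants: 1, (2E,6E)-farnesyl acetate
Product: 2, (2E,6E)-10-bromo-11-hydroxy-3,7,11-trimethyldodeca-2,6-dien-1-yl acetate (racemic at C10)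
Conditions: NBS (1.1 equiv), THF/H2O (ca. 2:1, near the cloud point), 0 °C, 1–2 h
Reagents that add atoms: N-bromosuccinimide, O=C1CCC(=O)N1Br; water, O
Why: In this van Tamelen terminal-selective bromohydrin formation, aqueous THF leaves the terminal alkene most exposed (the C2 alkene is also deactivated by the allylic acetate) and water opens the bromonium ion at tertiary C11 (Markovnikov), giving a racemic C10 centre that Step 2 erases.

**Step 2**
Reactants: 2
Product: 3, (2E,6E)-11-hydroxy-3,7,11-trimethyldodeca-2,6-dien-1-yl acetate
Conditions: n-Bu3SnH (1.5 equiv), AIBN (0.1 equiv), PhMe (0.3 M), 80 °C, 1 h; KF work-up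
Reagents that add atoms: none
Why: In this radical-chain hydrodebromination, the secondary C10 radical is 4-pentenyl-type (4-exo and 5-endo closure both disfavoured) and concentrated stannane traps it before any 1,5-H shift, while the acetate, tertiary OH and both E-alkenes are inert.

**Step 3**
Reactants: 3
Product: 4, (2E,6E)-3,7,11-trimethyldodeca-2,6-diene-1,11-diyl diacetate
Conditions: Ac2O (4 equiv), Et3N (5 equiv), DMAP (0.3 equiv), CH2Cl2, rt, 24–36 h
Reagents that add atoms: acetic anhydride, CC(=O)OC(C)=O
Why: Steglich–Höfle DMAP-catalysed acylation (via the N-acetylpyridinium ion) esterifies hindered tertiary alcohols without acid, which avoids elimination and cation–olefin cyclisation.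

**Step 4**
Reactants: 4
Product: 5, (6E,10E)-12-hydroxy-2,6,10-trimethyldodeca-6,10-dien-2-yl acetate
Conditions: K2CO3 (0.5 equiv), MeOH, 0 °C, 1–2 h (TLC control)
Reagents that add atoms: none
Why: In this chemoselective transesterification, the unhindered primary allylic acetate is methanolysed far faster than the tertiary acetate, which survives.

**Step 5**
Reactants: 5; 6, methyl 3,4-dihydroxy-5-methoxybenzoate (1.5 equiv)
Product: 7, methyl 4-{[(2E,6E)-11-acetoxy-3,7,11-trimethyldodeca-2,6-dien-1-yl]oxy}-3-hydroxy-5-methoxybenzoate
Conditions: PPh3 (1.2 equiv), DIAD (1.2 equiv, slow addition), THF, 0 °C → rt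
Reagents that add atoms: none (PPh3 and DIAD leave no atoms)
Why: In this Mitsunobu etherification, the more acidic 4-OH (para to the ester) is deprotonated and displaces the primary allylic oxyphosphonium by SN2 with the E-geometry retained, excess 6 limits bis-alkylation, and any 3-O isomer has no free ortho site and so is inert in Step 6.

**Step 6**
Reactants: 7
Product: 8, methyl 4-{[(2E,6E)-11-acetoxy-3,7,11-trimethyldodeca-2,6-dien-1-yl]oxy}-2-formyl-3-hydroxy-5-methoxybenzoate
Conditions: anhydrous MgCl2 (3 equiv), Et3N (6 equiv), (CH2O)n (10 equiv), MeCN, reflux, 6–16 h; cold 10% citric acid work-up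
Reagents that add atoms: paraformaldehyde (as formaldehyde), C=O
Why: In this Casnati–Skattebøl ortho-formylation, the Mg phenoxide delivers CH2O through a cyclic transition state only to C2 (the sole open ortho site, also para to OMe) and a second CH2O oxidises the benzylic alkoxide, while any alkoxide that instead lactonises onto the neighbouring ester is already 9 and passes unchanged through Step 7.

**Step 7**
Reactants: 8
Product: 9, farnesylemefuranone F
Conditions: NaBH4 (1.2 equiv), MeOH/THF (1:1), 0 °C, 30 min; then 10% citric acid, rt
Reagents that add atoms: none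
Why: Borohydride reduces the aldehyde chemoselectively (the aryl ester and tertiary acetate are untouched), and the benzylic alkoxide then undergoes spontaneous 5-exo-trig lactonisation onto the ortho methyl ester with loss of MeOH, closing the phthalide.

## Compound list
| No. | Name | SMILES | Role |
|---|---|---|---|
| 1 | (2E,6E)-farnesyl acetate | CC(=O)OC/C=C(\C)CC/C=C(\C)CCC=C(C)C | starting material |
| 2 | (2E,6E)-10-bromo-11-hydroxy-3,7,11-trimethyldodeca-2,6-dien-1-yl acetate (racemic) | CC(=O)OC/C=C(\C)CC/C=C(\C)CCC(Br)C(C)(C)O | intermediate |
| 3 | (2E,6E)-11-hydroxy-3,7,11-trimethyldodeca-2,6-dien-1-yl acetate | CC(=O)OC/C=C(\C)CC/C=C(\C)CCCC(C)(C)O | intermediate |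
| 4 | (2E,6E)-3,7,11-trimethyldodeca-2,6-diene-1,11-diyl diacetate | CC(=O)OC/C=C(\C)CC/C=C(\C)CCCC(C)(C)OC(C)=O | intermediate |
| 5 | (6E,10E)-12-hydroxy-2,6,10-trimethyldodeca-6,10-dien-2-yl acetate | OC/C=C(\C)CC/C=C(\C)CCCC(C)(C)OC(C)=O | intermediate |
| 6 | methyl 3,4-dihydroxy-5-methoxybenzoate | COC(=O)c1cc(O)c(O)c(OC)c1 | starting material |
| 7 | methyl 4-{[(2E,6E)-11-acetoxy-3,7,11-trimethyldodeca-2,6-dienyl]oxy}-3-hydroxy-5-methoxybenzoate | COC(=O)c1cc(O)c(OC/C=C(\C)CC/C=C(\C)CCCC(C)(C)OC(C)=O)c(OC)c1 | intermediate |
| 8 | methyl 4-{[(2E,6E)-11-acetoxy-3,7,11-trimethyldodeca-2,6-dienyl]oxy}-2-formyl-3-hydroxy-5-methoxybenzoate | COC(=O)c1cc(OC)c(OC/C=C(\C)CC/C=C(\C)CCCC(C)(C)OC(C)=O)c(O)c1C=O | intermediate |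
| 9 | farnesylemefuranone F, (6E,10E)-12-[(4-hydroxy-6-methoxy-1-oxo-1,3-dihydroisobenzofuran-5-yl)oxy]-2,6,10-trimethyldodeca-6,10-dien-2-yl acetate | COc1cc2c(c(O)c1OC/C=C(\C)CC/C=C(\C)CCCC(C)(C)OC(C)=O)COC2=O | target |

## Summary
Total steps: 7.
Longest linear sequence: 7 (1 → 9). Compound 6 enters at Step 5.

**Steps most likely to fail**
1. **Step 6.** C2 is hindered and next to the ester, and the allylic aryl ether must tolerate warm Mg(II).
   - Fallback: build the core first. Put a benzyl placeholder on O-4 of 6.
   - The robust arene can then be brominated at C2 (ortho to the OH), followed by Stille hydroxymethylation (Bu3SnCH2OH, Pd) with lactonisation.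
   - Hydrogenolysis gives 4,5-dihydroxy-6-methoxyphthalide, and 5 is attached last at the more acidic 5-OH (para to the lactone C=O).
2. **Step 5.** O-4 versus O-3 selectivity and possible catechol–phosphorane formation are the concerns.
   - Fallback: block O-3 instead of relying on pKa. Peracetylate 6 and convert 5 to its allylic bromide (MsCl/Et3N, then LiBr).
   - Carry out the selective 4-O-deacetylative alkylation (K2CO3, KI, acetone), in which only the para-acetate is lost.
   - Remove the 3-OAc by brief K2CO3/MeOH treatment, which the tertiary acetate survives.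
3. **Step 1.** Terminal versus internal alkene selectivity gives only a moderate yield.
   - Fallback: replace the bromonium chemistry with terminal-selective Sharpless dihydroxylation of 1 to the 10,11-diol.
   - Deoxygenate the secondary C10-OH by Barton–McCombie reaction (thiocarbonyldiimidazole, then Bu3SnH) to reach 3.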